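1. Numbering follows daucane: C1 (quaternary, carries CH3-15, β), C2, C3, C4 (carbinol with isopropyl) and C5 (ring-fusion CH) form the five-membered ring; C5, C6 (O), C7, C8 (carries CH3-14), C9, C10 (O) and C1 form the seven-membered ring.
2. Retrosynthetic cuts, in order: both angelate acyl C–O bonds; the C4–isopropyl bond (ketone plus isopropyl nucleophile); C6–O and C5–H (back to a C5=C6 alkene, served from O10 through a silicon tether); C1–C10 with C6–C8 re-formed, which contracts the seven-membered ring to a cyclopropane C6–C7–C8; finally the two cyclopropane bonds at C8 (diene plus vinyl diazoacetate).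
3. Enabling feature: ring C1–C5–C6–C7–C8–C9–C10 holds the C8=C9 alkene, an sp3 C7 and, at C5–C6, the H/O pair of a former alkene. It is a cyclohepta-1,4-diene in disguise, the product of a [3,3] shift of a cis-divinylcyclopropane (C6–C7–C8) whose vinyl termini are C1 (ring-alkene carbon of a cyclopentene) and C10 (enol-ether carbon that becomes the allylic C–O centre).
4. Forward order: the five-membered ring is bought; an asymmetric Rh2(S-DOSP)4-catalysed carbenoid cyclopropanation makes the three-membered ring, which expands to the seven-membered ring. Helpers are the ester on C8 (carbenoid acceptor, later reduced to CH3-14), the dioxolane at C4 and the O10–Si–C6 tether.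
5. Stereochemistry: the chiral catalyst fixes the cyclopropane and the boat transition state relays it to C1 and C10. The 10α-oxygen tether delivers H (C5) and Si (C6, later O with retention) to the α face. The angular β-methyl steers isopropyl to the α face of the C4 ketone. The (Z)-acyl geometry comes from angelic acid.

Key step: step 5

Assumption: the facial sense of Rh2(S-DOSP)4 [DOSP = N-(4-dodecylbenzenesulfonyl)prolinate] is taken from the usual model for donor/acceptor carbenoids (the S catalyst gives the (1R,2S)-cyclopropane from styrene and methyl phenyldiazoacetate); if the sense is the reverse, the R catalyst is used and nothing else changes.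

**Route**

Step 1
Reactants: 1 2-bromo-3-methylcyclopent-2-en-1-one
Product: 2 6-bromo-7-methyl-1,4-dioxaspiro[4.4]non-6-ene
Conditions: HOCH2CH2OH, p-TsOH (cat.), benzene, reflux, azeotropic removal of water
Reagents that add atoms: ethylene glycol, OCCO
Why: Acid-catalysed ketalization masks the C4 carbonyl for the later hydride steps, the α-bromine holding the ring alkene in place; no stereocenter is formed.

Step 2
Reactants: 2 6-bromo-7-methyl-1,4-dioxaspiro[4.4]non-6-ene
Product: 3 6-ethenyl-7-methyl-1,4-dioxaspiro[4.4]non-6-ene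
Conditions: CH2=CHSnBu3, Pd(PPh3)4 (5 mol%), PhMe, 100 °C
Reagents that add atoms: tributyl(vinyl)stannane, C=C[Sn](CCCC)(CCCC)CCCC
Why: Stille cross-coupling of the alkenyl bromide gives the 1,3-diene whose terminal vinyl group is the only alkene open to a bulky carbenoid; no stereocenter is formed.

Step 3
Reactants: 4 2-[(tert-butyldimethylsilyl)oxy]acetaldehyde; 5 ethyl diazoacetate
Product: 6 ethyl 4-[(tert-butyldimethylsilyl)oxy]-2-diazo-3-hydroxybutanoate (racemic)
Conditions: DBU (10 mol%), MeCN, 23 °C
Reagents that add atoms: none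
Why: Amine-catalysed aldol-type addition of the diazoacetate α-carbon to the aldehyde; the new carbinol centre is racemic and is removed in step 4.

Step 4
Reactants: 6 ethyl 4-[(tert-butyldimethylsilyl)oxy]-2-diazo-3-hydroxybutanoate
Product: 7 ethyl (3E)-4-[(tert-butyldimethylsilyl)oxy]-2-diazobut-3-enoate
Conditions: POCl3, Et3N, CH2Cl2, 0 °C; used at once
Reagents that add atoms: none
Why: Dehydration through the dichlorophosphate (anti elimination into conjugation with the diazo ester) should give the (E)-siloxyvinyl diazoacetate, the geometry that later fixes C10.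

Step 5
Reactants: 3 6-ethenyl-7-methyl-1,4-dioxaspiro[4.4]non-6-ene; 7 ethyl (3E)-4-[(tert-butyldimethylsilyl)oxy]-2-diazobut-3-enoate
Product: 9 ethyl (1S,10R)-10-[(tert-butyldimethylsilyl)oxy]-4,4-(ethylenedioxy)-11,12,13-trinordauca-5,8-dien-14-oate, via cis-divinylcyclopropane 8 (not isolated)
Conditions: Rh2(S-DOSP)4 (1 mol%), pentane, slow addition of 7, −78 → 23 °C; then PhMe, 100 °C
Reagents that add atoms: none
Why: The Rh2(S-DOSP)4-bound carbenoid formed from 7 with loss of N2 adds to the terminal vinyl group of 3 in a concerted asynchronous [2+1] event to give cis-divinylcyclopropane 8 (ring C6–C7–C8), which on warming undergoes a [3,3]-sigmatropic (Cope) shift through the boat transition state, making the C1–C10 σ bond while C6–C8 breaks. The closest known reaction type is the tandem cyclopropanation/Cope rearrangement of vinyl diazoacetates with 1,3-dienes (formal [4+3] cycloaddition). The three-membered ring closes by carbene addition and the seven-membered ring closes by ring expansion of that cyclopropane (a pericyclic 3→7 enlargement, not an exo or endo cyclisation). C1 and C10 are set relative to each other by the boat geometry (the ring methyl is forced inside and the (E)-enol ether puts H inside and OSi outside, so CH3 and the C10 oxygen end up trans), and their absolute sense is relayed from the cyclopropane centres C6 and C8 fixed by Rh2(S-DOSP)4. The step needs site selectivity (only the monosubstituted vinyl of 3 reacts; the tetrasubstituted ring alkene and the trans enol ether are inert to the donor/acceptor carbenoid), cis diastereoselectivity (the alkene substituent is placed cis to the carbenoid vinyl group, as is usual for this carbenoid class) and retention of the (E)-enol ether, any (Z)-isomer needing two inside groups and staying behind. The ester on C8 is the helper that tames the carbenoid and is reduced to CH3-14 in steps 6 and 7.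

Step 6
Reactants: 9 ethyl (1S,10R)-10-[(tert-butyldimethylsilyl)oxy]-4,4-(ethylenedioxy)-11,12,13-trinordauca-5,8-dien-14-oate
Product: 10 (1S,10R)-10-[(tert-butyldimethylsilyl)oxy]-4,4-(ethylenedioxy)-11,12,13-trinordauca-5,8-dien-14-ol
Conditions: iBu2AlH (2.5 equiv), CH2Cl2, −78 °C; aq. potassium sodium tartrate
Reagents that add atoms: none
Why: 1,2-Reduction of the conjugated ester by iBu2AlH gives the primary allylic alcohol and leaves ketal, silyl ether and alkenes alone; no stereocenter changes.

Step 7
Reactants: 10 (1S,10R)-10-[(tert-butyldimethylsilyl)oxy]-4,4-(ethylenedioxy)-11,12,13-trinordauca-5,8-dien-14-ol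
Product: 12 (1S,10R)-10-[(tert-butyldimethylsilyl)oxy]-4,4-(ethylenedioxy)-11,12,13-trinordauca-5,8-diene, via allylic mesylate 11 (not isolated)
Conditions: MsCl, Et3N, CH2Cl2, −40 °C; then LiBHEt3, THF, −40 → 0 °C
Reagents that add atoms: none
Why: Sulfonylation followed by SN2 hydride displacement at the primary allylic carbon turns the helper carbon into CH3-14, direct attack being favoured because the SN2' carbon C9 sits next to the neopentyl, silyloxy-bearing C10.

Step 8
Reactants: 12 (1S,10R)-10-[(tert-butyldimethylsilyl)oxy]-4,4-(ethylenedioxy)-11,12,13-trinordauca-5,8-diene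
Product: 13 (1S,10R)-4,4-(ethylenedioxy)-11,12,13-trinordauca-5,8-dien-10-ol
Conditions: Bu4NF, THF, 23 °C
Reagents that add atoms: none
Why: Fluoride-induced desilylation frees the 10α-hydroxyl that anchors the tether; stereocenters are untouched.

Step 9
Reactants: 13 (1S,10R)-4,4-(ethylenedioxy)-11,12,13-trinordauca-5,8-dien-10-ol
Product: 15 (1S,5R,6S,10R)-4,4-(ethylenedioxy)-6,10-[(diisopropylsilanediyl)oxy]-11,12,13-trinordauc-8-ene (Si on C6 α; O on C10 α; H5 α), via hydrosilyl ether 14 (not isolated)
Conditions: iPr2SiHCl, imidazole, CH2Cl2, 0 °C; then Pt2(dvds)3 (1 mol%; dvds = (CH2=CHSiMe2)2O), PhMe, 60 °C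
Reagents that add atoms: chlorodiisopropylsilane, CC(C)[SiH](Cl)C(C)C
Why: Silylation of the only hydroxyl and Pt2(dvds)3-catalysed intramolecular hydrosilylation (Tamao type) let the 10α-O–Si–H arm reach C5=C6 only from the α face and add syn, silicon to the less substituted C6 and hydrogen to C5, so that H5 is α (trans ring fusion) and the C6–Si bond is α, the six-membered siloxane being preferred because every other mode would place silicon on a fully substituted carbon (C5 or C8).

Step 10
Reactants: 15 (1S,5R,6S,10R)-4,4-(ethylenedioxy)-6,10-[(diisopropylsilanediyl)oxy]-11,12,13-trinordauc-8-ene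
Product: 16 (1S,5R,6S,10R)-6,10-[(diisopropylsilanediyl)oxy]-11,12,13-trinordauc-8-en-4-one
Conditions: pyridinium p-toluenesulfonate, acetone/H2O (10:1), 40 °C
Reagents that add atoms: water, O
Why: Mild acid hydrolysis of the dioxolane frees the C4 ketone, while the hindered diisopropylsilyl ether bridge should survive and C5 has no β-leaving group (silicon, not oxygen, on C6) to invite elimination.

Step 11
Reactants: 16 (1S,5R,6S,10R)-6,10-[(diisopropylsilanediyl)oxy]-11,12,13-trinordauc-8-en-4-one
Product: 17 (1S,4R,5R,6S,10R)-6,10-[(diisopropylsilanediyl)oxy]dauc-8-en-4-ol (4β-OH; 4α-isopropyl)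
Conditions: iPrMgCl, CeCl3, THF, −78 → 0 °C; aq. NH4Cl
Reagents that add atoms: isopropylmagnesium chloride, CC(C)[Mg]Cl
Why: 1,2-Addition of iPrCeCl2 (organocerium addition) to the hindered, enolisable ketone: on the trans-fused ring system the pseudo-axial CH3-15 shields the β face, so isopropyl should enter from the α face next to the small axial H5 and set the 4β-hydroxyl, while the weakly basic iPrCeCl2 spares the C5 centre.

Step 12
Reactants: 17 (1S,4R,5R,6S,10R)-6,10-[(diisopropylsilanediyl)oxy]dauc-8-en-4-ol
Product: 18 (1S,4R,5S,6S,10R)-dauc-8-ene-4,6,10-triol (4β,6α,10α)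
Conditions: 30% H2O2, KF, KHCO3, THF/MeOH (1:1), 50 °C
Reagents that add atoms: hydrogen peroxide, OO
Why: Tamao–Fleming oxidation replaces the C6–Si bond by C6–OH with retention (6α) and releases the 10α-hydroxyl.

Step 13
Reactants: 18 (1S,4R,5S,6S,10R)-dauc-8-ene-4,6,10-triol; 19 angelic acid
Product: 21 (1S,4R,5S,6S,10R)-4-hydroxydauc-8-ene-6,10-diyl bis[(2Z)-2-methylbut-2-enoate], via mixed anhydride 20 (not isolated)
Conditions: 19 (2.5 equiv), 2,4,6-Cl3C6H2COCl (2.5 equiv), Et3N, PhMe, 23 °C; then 18, PhMe, 80 °C
Reagents that add atoms: angelic acid (second equivalent of 19), C/C=C(/C)C(=O)O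
Why: Yamaguchi esterification through the mixed anhydride, run without a nucleophilic catalyst, should build in two molecules of 19 by acylating both secondary hydroxyls, keep the (Z)-geometry of the angeloyl group and leave the tertiary C4 hydroxyl free.

**Compound list**

1 | 2-bromo-3-methylcyclopent-2-en-1-one | CC1=C(Br)C(=O)CC1 | starting material
2 | 6-bromo-7-methyl-1,4-dioxaspiro[4.4]non-6-ene | CC1=C(Br)C2(CC1)OCCO2 | intermediate
3 | 6-ethenyl-7-methyl-1,4-dioxaspiro[4.4]non-6-ene | C=CC1=C(C)CCC12OCCO2 | intermediate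
4 | 2-[(tert-butyldimethylsilyl)oxy]acetaldehyde | O=CCO[Si](C)(C)C(C)(C)C | starting material
5 | ethyl diazoacetate | CCOC(=O)C=[N+]=[N-] | starting material
6 | ethyl 4-[(tert-butyldimethylsilyl)oxy]-2-diazo-3-hydroxybutanoate (racemic) | CCOC(=O)C(=[N+]=[N-])C(O)CO[Si](C)(C)C(C)(C)C | intermediate
7 | ethyl (3E)-4-[(tert-butyldimethylsilyl)oxy]-2-diazobut-3-enoate | CCOC(=O)C(=[N+]=[N-])/C=C/O[Si](C)(C)C(C)(C)C | intermediate
8 | ethyl (1R,2S)-1-[(E)-2-[(tert-butyldimethylsilyl)oxy]ethenyl]-2-(7-methyl-1,4-dioxaspiro[4.4]non-6-en-6-yl)cyclopropane-1-carboxylate (cis-divinylcyclopropane) | CCOC(=O)[C@]1(/C=C/O[Si](C)(C)C(C)(C)C)C[C@H]1C1=C(C)CCC12OCCO2 | intermediate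
9 | ethyl (1S,10R)-10-[(tert-butyldimethylsilyl)oxy]-4,4-(ethylenedioxy)-11,12,13-trinordauca-5,8-dien-14-oate (1β-CH3; 10α-OSi) | CC(C)(C)[Si](C)(C)O[C@@H]1C=C(C(=O)OCC)CC=C2C3(OCCO3)CC[C@]12C | intermediate
10 | (1S,10R)-10-[(tert-butyldimethylsilyl)oxy]-4,4-(ethylenedioxy)-11,12,13-trinordauca-5,8-dien-14-ol | CC(C)(C)[Si](C)(C)O[C@@H]1C=C(CO)CC=C2C3(OCCO3)CC[C@]12C | intermediate
11 | methanesulfonate of 10 (allylic mesylate) | CC(C)(C)[Si](C)(C)O[C@@H]1C=C(COS(C)(=O)=O)CC=C2C3(OCCO3)CC[C@]12C | intermediate
12 | (1S,10R)-10-[(tert-butyldimethylsilyl)oxy]-4,4-(ethylenedioxy)-11,12,13-trinordauca-5,8-diene | CC(C)(C)[Si](C)(C)O[C@@H]1C=C(C)CC=C2C3(OCCO3)CC[C@]12C | intermediate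
13 | (1S,10R)-4,4-(ethylenedioxy)-11,12,13-trinordauca-5,8-dien-10-ol (10α-OH) | O[C@@H]1C=C(C)CC=C2C3(OCCO3)CC[C@]12C | intermediate
14 | (1S,10R)-10-[(diisopropylsilyl)oxy]-4,4-(ethylenedioxy)-11,12,13-trinordauca-5,8-diene (Si–H ether) | CC(C)[SiH](C(C)C)O[C@@H]1C=C(C)CC=C2C3(OCCO3)CC[C@]12C | intermediate
15 | (1S,5R,6S,10R)-4,4-(ethylenedioxy)-6,10-[(diisopropylsilanediyl)oxy]-11,12,13-trinordauc-8-ene (Si on C6 α; O on C10 α; H5 α) | CC(C)[Si]3(C(C)C)[C@H]1CC(C)=C[C@@H](O3)[C@@]2(C)CCC4(OCCO4)[C@H]12 | intermediate
16 | (1S,5R,6S,10R)-6,10-[(diisopropylsilanediyl)oxy]-11,12,13-trinordauc-8-en-4-one | CC(C)[Si]3(C(C)C)[C@H]1CC(C)=C[C@@H](O3)[C@@]2(C)CCC(=O)[C@H]12 | intermediate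
17 | (1S,4R,5R,6S,10R)-6,10-[(diisopropylsilanediyl)oxy]dauc-8-en-4-ol (4β-OH; 4α-isopropyl) | CC(C)[Si]3(C(C)C)[C@H]1CC(C)=C[C@@H](O3)[C@@]2(C)CC[C@@](O)(C(C)C)[C@H]12 | intermediate
18 | (1S,4R,5S,6S,10R)-dauc-8-ene-4,6,10-triol (4β,6α,10α) | O[C@H]1CC(C)=C[C@@H](O)[C@@]2(C)CC[C@@](O)(C(C)C)[C@H]12 | intermediate
19 | angelic acid, (2Z)-2-methylbut-2-enoic acid | C/C=C(/C)C(=O)O | starting material
20 | (2Z)-2-methylbut-2-enoic 2,4,6-trichlorobenzoic anhydride | C/C=C(/C)C(=O)OC(=O)c1c(Cl)cc(Cl)cc1Cl | intermediate
21 | (1S,4R,5S,6S,10R)-4-hydroxydauc-8-ene-6,10-diyl bis[(2Z)-2-methylbut-2-enoate] (4β-OH; 6α,10α-diangelate) | C/C=C(/C)C(=O)O[C@H]1CC(C)=C[C@@H](OC(=O)/C(C)=C\C)[C@@]2(C)CC[C@@](O)(C(C)C)[C@H]12 | target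

**Count**

Total steps: 13. Longest linear sequence: 11 steps (1 → 21 through steps 1, 2 and 5–13; equally 4 and 5 → 21 through steps 3–13).

**Steps most likely to fail, with fallbacks**

Step 5. The shift has to form a quaternary centre with a methyl group pointing inside the boat. If it is slow, reversible homolysis or polar opening of the ester-bearing cyclopropane bond may compete, which would erode enantiopurity or divert material to the trans isomer or a cyclopentene. Fallback: the order is changed so that the acceptor is removed before the ring expansion. Setting out from 8, isolated after the cyclopropanation at low temperature, reduction with iBu2AlH (CH2Cl2, −78 °C) should give [(1R,2R)-1-[(E)-2-[(tert-butyldimethylsilyl)oxy]ethenyl]-2-(7-methyl-1,4-dioxaspiro[4.4]non-6-en-6-yl)cyclopropyl]methanol F1, which lacks the radical- and anion-stabilising ester. Heating F1 in toluene (100–110 °C) should then deliver the rearranged allylic alcohol directly, and the route is rejoined at 10.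

Step 9. A Pt–H intermediate may move the skipped 5,8-diene into conjugation, insertion may fail at the alkene flanked by two quaternary carbons, or the silane may add to the allylic C8=C9 bond. Fallback: a stoichiometric, metal-free syn addition under steric control in place of the tethered catalytic one. Setting out from 13, BH3·THF (excess, 0 → 23 °C; the free hydroxyl consumes one B–H with loss of H2) should add to C5=C6 from the α face, opposite the β angular methyl as in the hydroboration of steroidal 5-enes, with boron on the unhindered C6, while C9 of the other alkene is shielded by the oxygen-bearing neopentyl C10; oxidation with NaBO3·4H2O gives (1S,5S,6S,10R)-4,4-(ethylenedioxy)-11,12,13-trinordauc-8-ene-6,10-diol F2. Ketal hydrolysis (pyridinium p-toluenesulfonate, aqueous acetone) gives (1S,5S,6S,10R)-6,10-dihydroxy-11,12,13-trinordauc-8-en-4-one F3. Addition of excess iPrMgCl/CeCl3 (THF, −78 °C) to F3 returns to the route at 18.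

Step 13. Acylation of the neopentyl C10 hydroxyl may stall, and the base and heat may isomerise the (Z)-acyl group to the (E)-isomer (tiglate). Fallback: the (Z)-alkene is built after the ester bonds. Setting out from 18, both secondary hydroxyls are esterified with 2-[bis(2,2,2-trifluoroethoxy)phosphoryl]propanoic acid (DCC, DMAP, CH2Cl2) to give (1S,4R,5S,6S,10R)-4-hydroxydauc-8-ene-6,10-diyl bis{2-[bis(2,2,2-trifluoroethoxy)phosphoryl]propanoate} F4 (mixture at the two phosphonate-bearing carbons). A double Still–Gennari olefination of F4 with acetaldehyde (KN(SiMe3)2, 18-crown-6, THF, −78 °C) should form both (Z)-2-methylbut-2-enoates and arrive at 21.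

**Further compounds**

F1 | step 5 | [(1R,2R)-1-[(E)-2-[(tert-butyldimethylsilyl)oxy]ethenyl]-2-(7-methyl-1,4-dioxaspiro[4.4]non-6-en-6-yl)cyclopropyl]methanol | OC[C@]1(/C=C/O[Si](C)(C)C(C)(C)C)C[C@H]1C1=C(C)CCC12OCCO2
F2 | step 9 | (1S,5S,6S,10R)-4,4-(ethylenedioxy)-11,12,13-trinordauc-8-ene-6,10-diol | O[C@H]1CC(C)=C[C@@H](O)[C@@]2(C)CCC3(OCCO3)[C@H]12
F3 | step 9 | (1S,5S,6S,10R)-6,10-dihydroxy-11,12,13-trinordauc-8-en-4-one | O[C@H]1CC(C)=C[C@@H](O)[C@@]2(C)CCC(=O)[C@H]12
F4 | step 13 | (1S,4R,5S,6S,10R)-4-hydroxydauc-8-ene-6,10-diyl bis{2-[bis(2,2,2-trifluoroethoxy)phosphoryl]propanoate} | CC(C(=O)O[C@H]1CC(C)=C[C@@H](OC(=O)C(C)P(=O)(OCC(F)(F)F)OCC(F)(F)F)[C@@]2(C)CC[C@@](O)(C(C)C)[C@H]12)P(=O)(OCC(F)(F)F)OCC(F)(F)F
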